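**Retrosynthetic overview**

- Sarmentosumin C ⇐ global O-debenzylation ⇐ C6–CH2 bond made by o-quinone-methide Friedel–Crafts alkylation of an 8-benzylated (2S)-pinocembrin with a tetra-aryl salicyl alcohol; C8 is already occupied, so C6 is the only nucleophilic site.
- 8-Benzylated flavanone ⇐ acyclic δ-hydroxy-diketo-dioxinone: ring C closes first (cyclodehydration, carbinol C–O bond kept, so C2 is (S) by retention), then ring A (dioxinone → acylketene → C-acylation and aromatisation) in the same operation.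
- Acyclic precursor ⇐ 2,2,6-trimethyl-1,3-dioxin-4-one by γ-benzylation, γ-acetylation and dianion Claisen with the Weinreb amide of (S)-3-hydroxy-3-phenylpropanoic acid.
- Side chain ⇐ one Suzuki benzylation, two tosylhydrazone/boronic acid reductive couplings with formylphenylboronic acids, then NaBH4.
- All phenolic rings and the B ring are bought; only rings C and A are built, in that order.

Assumption: 2-(benzyloxy)benzyl bromide, ethyl (S)-3-hydroxy-3-phenylpropanoate and the two formylphenylboronic acids are taken as catalogue reagents.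

**Route**

Step 1
Reactants: 1 2,2,6-trimethyl-4H-1,3-dioxin-4-one; 2 2-(benzyloxy)benzyl bromide
Product: 3 6-{2-[2-(benzyloxy)phenyl]ethyl}-2,2-dimethyl-4H-1,3-dioxin-4-one
Conditions: 1 (1.3 equiv), LDA, THF/DMPU, −78 °C; then 2, −78 → −20 °C
Reagents that add atoms: none
Why: Alkylation of the lithium dienolate of 1 (vinylogous ester enolate alkylation) is γ-selective with reactive benzylic bromides in THF/DMPU and the aryl benzyl ether is inert to LDA; no stereocenter is formed.

Step 2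
Reactants: 3 6-{2-[2-(benzyloxy)phenyl]ethyl}-2,2-dimethyl-4H-1,3-dioxin-4-one
Product: 4 6-{1-[2-(benzyloxy)phenyl]-3-oxobutan-2-yl}-2,2-dimethyl-4H-1,3-dioxin-4-one (racemic)
Conditions: LiHMDS (2.1 equiv), THF, −78 °C; AcCl (1.0 equiv), −78 → −40 °C; aq NH4Cl
Reagents that add atoms: acetyl chloride, CC(=O)Cl
Why: The γ-lithiated dioxinone is C-acylated at the exocyclic carbon (vinylogous Claisen-type acylation, the second equivalent of base absorbs the more acidic product); the new CH centre is racemic and enolisable and later becomes aromatic C8.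

Step 3
Reactants: 5 ethyl (S)-3-hydroxy-3-phenylpropanoate
Product: 6 (S)-3-hydroxy-N-methoxy-N-methyl-3-phenylpropanamide
Conditions: MeNH(OMe)·HCl, i-PrMgCl, THF, −20 → 0 °C
Reagents that add atoms: N,O-dimethylhydroxylamine hydrochloride, CNOC.Cl
Why: Magnesium-amide aminolysis of the ester (Weinreb amide formation) tolerates the free secondary alcohol as its alkoxide and does not touch the carbinol C–O bond, so the (S) centre is carried over unchanged.

Step 4
Reactants: 4 6-{1-[2-(benzyloxy)phenyl]-3-oxobutan-2-yl}-2,2-dimethyl-4H-1,3-dioxin-4-one; 6 (S)-3-hydroxy-N-methoxy-N-methyl-3-phenylpropanamide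
Product: 7 6-{(7S)-1-[2-(benzyloxy)phenyl]-7-hydroxy-3,5-dioxo-7-phenylheptan-2-yl}-2,2-dimethyl-4H-1,3-dioxin-4-one (epimers at chain C2, enolised open-chain form, used crude)
Conditions: 4, LDA (2.1 equiv), THF, −78 → −40 °C; then lithium alkoxide of 6 (6 + LDA 1.0 equiv, −78 °C), −78 → −20 °C; aq NH4Cl (pH 7)
Reagents that add atoms: none
Why: The terminal carbanion of the dianion of 4 (crossed Claisen-type acylation of a 1,3-dicarbonyl dianion) adds once to the Weinreb amide, whose chelated tetrahedral adduct survives until quench, while the lithium alkoxide keeps the (S) carbinol from retro-aldol and leaves it untouched.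

Step 5
Reactants: 7 6-{(7S)-1-[2-(benzyloxy)phenyl]-7-hydroxy-3,5-dioxo-7-phenylheptan-2-yl}-2,2-dimethyl-4H-1,3-dioxin-4-one
Product: 10 (2S)-8-[2-(benzyloxy)benzyl]-5,7-dihydroxy-2-phenylchroman-4-one, via dihydropyranone 8 (not isolated), via acylketene 9 (not isolated)
Conditions: Amberlyst-15 (H+), 4 Å MS, PhMe, 23 °C; cannula-filter into PhMe at 110 °C (final 5 mM), 1 h
Reagents that add atoms: none
Why: Proposed new method: acid cyclodehydration of the δ-hydroxy-β-diketone gives dihydropyranone 8 (known reaction type; the carbinol C–O bond is never broken, so (S) is retained as C2), then thermal retro-[4+2] of the dioxinone releases acetone and acylketene 9; because the oxygen that normally captures such a ketene as a pyranone is now the ring-C ether oxygen and the aldol (resorcylate) mode would need a bridgehead alkene, the only six-membered path left is bonding of the nucleophilic C5 of the vinylogous ester to the ketene carbon (6π-electrocyclisation of the enolised dienylketene; closest known types are the Danheiser-type dienylketene benzannulation and the biomimetic Claisen cyclisation of 3,5,7-triketo esters), and tautomerisation gives the phloroglucinol ring A.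

Step 6
Reactants: 2 2-(benzyloxy)benzyl bromide; 11 [4-(benzyloxy)-3-formylphenyl]boronic acid
Product: 12 2-(benzyloxy)-5-[2-(benzyloxy)benzyl]benzaldehyde
Conditions: Pd(PPh3)4 (3 mol %), K2CO3, DME/H2O, 80 °C
Reagents that add atoms: none
Why: Suzuki–Miyaura sp3–sp2 coupling of a benzylic bromide with an arylboronic acid tolerates the aldehyde and fixes the CH2 link para to the benzyloxy group of the new ring, where boron sat.

Step 7
Reactants: 12 2-(benzyloxy)-5-[2-(benzyloxy)benzyl]benzaldehyde; 11 [4-(benzyloxy)-3-formylphenyl]boronic acid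
Product: 14 2-(benzyloxy)-5-{2-(benzyloxy)-5-[2-(benzyloxy)benzyl]benzyl}benzaldehyde, via tosylhydrazone 13 (not isolated)
Conditions: TsNHNH2 (1.0 equiv), 4 Å MS, 1,4-dioxane, 80 °C; then 11 (1.5 equiv), K2CO3, 110 °C
Reagents that add atoms: none
Why: Barluenga reductive coupling: base converts the N-tosylhydrazone into a diazoalkane that is trapped by the boronic acid (1,2-aryl shift with loss of N2, then protodeboronation), giving the diarylmethane with the link para to OBn and ortho to the next formyl group.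

Step 8
Reactants: 14 2-(benzyloxy)-5-{2-(benzyloxy)-5-[2-(benzyloxy)benzyl]benzyl}benzaldehyde; 15 (3-formyl-4-hydroxyphenyl)boronic acid
Product: 17 5-{2-(benzyloxy)-5-{2-(benzyloxy)-5-[2-(benzyloxy)benzyl]benzyl}benzyl}-2-hydroxybenzaldehyde, via tosylhydrazone 16 (not isolated)
Conditions: TsNHNH2 (1.0 equiv), 4 Å MS, 1,4-dioxane, 80 °C; then 15 (1.5 equiv), K2CO3 (3 equiv), 110 °C
Reagents that add atoms: none
Why: Same Barluenga reductive coupling; 15 reacts as its phenoxide, and the ring it delivers is the only one with a free OH, which is the one needed next to the future benzylic alcohol.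

Step 9
Reactants: 17 5-{2-(benzyloxy)-5-{2-(benzyloxy)-5-[2-(benzyloxy)benzyl]benzyl}benzyl}-2-hydroxybenzaldehyde
Product: 18 4-{2-(benzyloxy)-5-{2-(benzyloxy)-5-[2-(benzyloxy)benzyl]benzyl}benzyl}-2-(hydroxymethyl)phenol
Conditions: NaBH4, THF/MeOH, 0 °C; neutral work-up
Reagents that add atoms: none
Why: Chemoselective carbonyl reduction with NaBH4 gives the salicyl alcohol that serves as the o-quinone methide precursor; nothing else in 17 is reducible.

Step 10
Reactants: 10 (2S)-8-[2-(benzyloxy)benzyl]-5,7-dihydroxy-2-phenylchroman-4-one; 18 4-{2-(benzyloxy)-5-{2-(benzyloxy)-5-[2-(benzyloxy)benzyl]benzyl}benzyl}-2-(hydroxymethyl)phenol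
Product: 20 (2S)-8-[2-(benzyloxy)benzyl]-6-{5-{2-(benzyloxy)-5-{2-(benzyloxy)-5-[2-(benzyloxy)benzyl]benzyl}benzyl}-2-hydroxybenzyl}-5,7-dihydroxy-2-phenylchroman-4-one, via o-quinone methide 19 (not isolated)
Conditions: ZnCl2 (3 equiv), 1,4-dioxane, 80 °C; 10 (1.3 equiv), 18 added slowly
Reagents that add atoms: none
Why: ZnCl2 chelates and ionises the salicyl alcohol to o-quinone methide 19, which is captured by the most nucleophilic carbon present (Friedel–Crafts-type conjugate addition); with C8 substituted, the phloroglucinol carbon C6 is the only site, and C2 is not involved.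

Step 11
Reactants: 20 tetra-O-benzyl sarmentosumin C (full name as in step 10)
Product: 21 sarmentosumin C, (2S)-5,7-dihydroxy-6-{2-hydroxy-5-{2-hydroxy-5-[2-hydroxy-5-(2-hydroxybenzyl)benzyl]benzyl}benzyl}-8-(2-hydroxybenzyl)-2-phenylchroman-4-one
Conditions: H2 (1 atm), 10% Pd/C, EtOAc/MeOH, 23 °C
Reagents that add atoms: none
Why: Hydrogenolysis of the four aryl benzyl ethers is neutral, leaves the diarylmethanes and the chelated aryl ketone alone and does not open the flavanone ring at 1 atm, so (2S) is kept.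

**Compound list**

1 | 2,2,6-trimethyl-4H-1,3-dioxin-4-one | CC1=CC(=O)OC(C)(C)O1 | starting material
2 | 2-(benzyloxy)benzyl bromide | BrCc1ccccc1OCc1ccccc1 | starting material
3 | 6-{2-[2-(benzyloxy)phenyl]ethyl}-2,2-dimethyl-4H-1,3-dioxin-4-one | CC1(C)OC(=O)C=C(CCc2ccccc2OCc2ccccc2)O1 | intermediate
4 | 6-{1-[2-(benzyloxy)phenyl]-3-oxobutan-2-yl}-2,2-dimethyl-4H-1,3-dioxin-4-one (racemic) | CC(=O)C(Cc1ccccc1OCc1ccccc1)C1=CC(=O)OC(C)(C)O1 | intermediate
5 | ethyl (S)-3-hydroxy-3-phenylpropanoate | CCOC(=O)C[C@H](O)c1ccccc1 | starting material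
6 | (S)-3-hydroxy-N-methoxy-N-methyl-3-phenylpropanamide | CON(C)C(=O)C[C@H](O)c1ccccc1 | intermediate
7 | 6-{(7S)-1-[2-(benzyloxy)phenyl]-7-hydroxy-3,5-dioxo-7-phenylheptan-2-yl}-2,2-dimethyl-4H-1,3-dioxin-4-one (epimers at chain C2) | CC1(C)OC(=O)C=C(O1)C(Cc2ccccc2OCc2ccccc2)C(=O)CC(=O)C[C@H](O)c3ccccc3 | intermediate
8 | 6-{2-[2-(benzyloxy)phenyl]-1-[(2S)-4-oxo-2-phenyl-3,4-dihydro-2H-pyran-6-yl]ethyl}-2,2-dimethyl-4H-1,3-dioxin-4-one | CC1(C)OC(=O)C=C(O1)C(Cc2ccccc2OCc2ccccc2)C3=CC(=O)C[C@H](O3)c4ccccc4 | intermediate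
9 | 5-[2-(benzyloxy)phenyl]-4-[(2S)-4-oxo-2-phenyl-3,4-dihydro-2H-pyran-6-yl]pent-1-ene-1,3-dione (acylketene) | O=C=CC(=O)C(Cc2ccccc2OCc2ccccc2)C3=CC(=O)C[C@H](O3)c4ccccc4 | intermediate
10 | (2S)-8-[2-(benzyloxy)benzyl]-5,7-dihydroxy-2-phenylchroman-4-one | O=C1C[C@@H](c2ccccc2)Oc2c(Cc3ccccc3OCc3ccccc3)c(O)cc(O)c21 | intermediate
11 | [4-(benzyloxy)-3-formylphenyl]boronic acid | O=Cc1cc(B(O)O)ccc1OCc1ccccc1 | starting material
12 | 2-(benzyloxy)-5-[2-(benzyloxy)benzyl]benzaldehyde | O=Cc1cc(Cc2ccccc2OCc2ccccc2)ccc1OCc1ccccc1 | intermediate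
13 | N-tosylhydrazone of 12 | Cc1ccc(cc1)S(=O)(=O)N/N=C/c1cc(Cc2ccccc2OCc2ccccc2)ccc1OCc1ccccc1 | intermediate
14 | 2-(benzyloxy)-5-{2-(benzyloxy)-5-[2-(benzyloxy)benzyl]benzyl}benzaldehyde | O=Cc1cc(Cc2cc(Cc3ccccc3OCc3ccccc3)ccc2OCc2ccccc2)ccc1OCc1ccccc1 | intermediate
15 | (3-formyl-4-hydroxyphenyl)boronic acid | O=Cc1cc(B(O)O)ccc1O | starting material
16 | N-tosylhydrazone of 14 | Cc1ccc(cc1)S(=O)(=O)N/N=C/c1cc(Cc2cc(Cc3ccccc3OCc3ccccc3)ccc2OCc2ccccc2)ccc1OCc1ccccc1 | intermediate
17 | 5-{2-(benzyloxy)-5-{2-(benzyloxy)-5-[2-(benzyloxy)benzyl]benzyl}benzyl}-2-hydroxybenzaldehyde | O=Cc1cc(Cc2cc(Cc3cc(Cc4ccccc4OCc4ccccc4)ccc3OCc3ccccc3)ccc2OCc2ccccc2)ccc1O | intermediate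
18 | 4-{2-(benzyloxy)-5-{2-(benzyloxy)-5-[2-(benzyloxy)benzyl]benzyl}benzyl}-2-(hydroxymethyl)phenol | OCc1cc(Cc2cc(Cc3cc(Cc4ccccc4OCc4ccccc4)ccc3OCc3ccccc3)ccc2OCc2ccccc2)ccc1O | intermediate
19 | 4-{2-(benzyloxy)-5-{2-(benzyloxy)-5-[2-(benzyloxy)benzyl]benzyl}benzyl}-6-methylidenecyclohexa-2,4-dien-1-one (o-quinone methide of 18) | C=C1C=C(Cc2cc(Cc3cc(Cc4ccccc4OCc4ccccc4)ccc3OCc3ccccc3)ccc2OCc2ccccc2)C=CC1=O | intermediate
20 | (2S)-8-[2-(benzyloxy)benzyl]-6-{5-{2-(benzyloxy)-5-{2-(benzyloxy)-5-[2-(benzyloxy)benzyl]benzyl}benzyl}-2-hydroxybenzyl}-5,7-dihydroxy-2-phenylchroman-4-one | O=C1C[C@@H](c2ccccc2)Oc2c(Cc3ccccc3OCc3ccccc3)c(O)c(Cc3cc(Cc4cc(Cc5cc(Cc6ccccc6OCc6ccccc6)ccc5OCc5ccccc5)ccc4OCc4ccccc4)ccc3O)c(O)c21 | intermediate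
21 | sarmentosumin C | O=C1C[C@@H](c2ccccc2)Oc2c(Cc3ccccc3O)c(O)c(Cc3cc(Cc4cc(Cc5cc(Cc6ccccc6O)ccc5O)ccc4O)ccc3O)c(O)c21 | target

**Totals**

Total step count: 11. Longest linear sequence: 6 steps (1 → 2 → 4 → 5 → 10 → 11; the side-chain arm 6 → 7 → 8 → 9 → 10 → 11 is equally long).

**Three steps most likely to fail, with fallbacks**

Step 5 is the least precedented step. The acylketene could oligomerise instead of closing ring A, or C2 could erode at 110 °C. The fallback sets out from 7. Heating 7 in PhMe/t-BuOH at 110 °C captures the ketene intermolecularly while the carbinol is still open-chain, giving tert-butyl (9S)-4-[2-(benzyloxy)benzyl]-9-hydroxy-3,5,7-trioxo-9-phenylnonanoate F1. At 0 °C, TFA then closes ring C and cleaves the tert-butyl ester, and added TFAA turns the β-keto acid into a mixed anhydride that C-acylates the dihydropyranone. This is a cold, acid-mediated intramolecular Friedel–Crafts-type acylation in place of the hot pericyclic closure, and it comes back to the route at 10.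

Step 8 may fail because the diazo intermediate can be intercepted by the formyl group or by the free phenol of 15. The fallback sets out from 14. NaBH4 gives the benzylic alcohol {2-(benzyloxy)-5-{2-(benzyloxy)-5-[2-(benzyloxy)benzyl]benzyl}phenyl}methanol F2. PBr3 converts it to 1-(benzyloxy)-2-(bromomethyl)-4-{2-(benzyloxy)-5-[2-(benzyloxy)benzyl]benzyl}benzene F3. A Pd-catalysed Suzuki–Miyaura coupling of F3 with 15, as in step 6, comes back at 17.

Step 10 may give oligomers of 18, or ZnCl2 and heat may erode C2. The fallback sets out from 10 and the aldehyde 17, so step 9 is skipped. PhB(OH)2 with catalytic propionic acid in refluxing PhMe (Dean–Stark) forms the C6–C bond inside a boron template ortho to O7, giving the (2S)-flavanone-fused 2-phenyl-4-aryl-4H-1,3,2-benzodioxaborin F4 (ring C6–CH(Ar)–O–B(Ph)–O–C7, Ar being the tetra-aryl unit of 17). Et3SiH/TFA then reduces the doubly benzylic C–O bond and releases the boron, coming back at 20.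

**Further compounds**

F1 | step 5 | tert-butyl (9S)-4-[2-(benzyloxy)benzyl]-9-hydroxy-3,5,7-trioxo-9-phenylnonanoate | CC(C)(C)OC(=O)CC(=O)C(Cc1ccccc1OCc1ccccc1)C(=O)CC(=O)C[C@H](O)c1ccccc1
F2 | step 8 | {2-(benzyloxy)-5-{2-(benzyloxy)-5-[2-(benzyloxy)benzyl]benzyl}phenyl}methanol | OCc1cc(Cc2cc(Cc3ccccc3OCc3ccccc3)ccc2OCc2ccccc2)ccc1OCc1ccccc1
F3 | step 8 | 1-(benzyloxy)-2-(bromomethyl)-4-{2-(benzyloxy)-5-[2-(benzyloxy)benzyl]benzyl}benzene | BrCc1cc(Cc2cc(Cc3ccccc3OCc3ccccc3)ccc2OCc2ccccc2)ccc1OCc1ccccc1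
F4 | step 10 | (2S)-flavanone-fused 2-phenyl-4-aryl-4H-1,3,2-benzodioxaborin from 10 and 17 (ring C6–CH(Ar)–O–B(Ph)–O–C7; CH epimers) | O=C1C[C@@H](c2ccccc2)Oc2c(Cc3ccccc3OCc3ccccc3)c3OB(c4ccccc4)OC(c4cc(Cc5cc(Cc6cc(Cc7ccccc7OCc7ccccc7)ccc6OCc6ccccc6)ccc5OCc5ccccc5)ccc4O)c3c(O)c21
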